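Everything rests on opening the benzene ring of the dihydrobenzofuran at C3a–C4 and C5–C6. This ring bears oxygen at C7a (O1) and at C6, meta to each other, with the acetyl group at C5 beside the phenol: the pattern left when a diene oxygenated at C7a and doubly at C6 captures an acetylenic ketone. A chiral 2,3-dihydrofuran that already holds the cis C2 isopropenyl and C3 silyloxy groups, extended at its enol-ether carbon by a bis(silyl) ketene acetal, therefore adds but-3-yn-2-one; loss of silanol aromatises the adduct, so arene, acetyl position and phenol arise in one operation. The side-chain acid is esterified last.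

Key step: step 10

Assumption: the sense of induction in step 1 follows the usual model for diisopinocampheylboranes [(+)-Ipc2BOMe, from (−)-α-pinene, delivering the allyl unit to the Re face of the aldehyde]; if the opposite sense were found, the enantiomeric borane would be used.
Assumption: 11 is drawn as the cyclic hemiketal although it equilibrates with the open-chain γ-hydroxy β-keto ester, and 12–14 are drawn as E isomers although either alkene geometry converges on diene 15.

Step 1
Reactants: 1 allyl methoxymethyl ether; 2 methacrolein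
Product: 4 (3S,4S)-3-(methoxymethoxy)-5-methylhexa-1,5-dien-4-ol, via allylborane 3 (not isolated)
Conditions: 1, s-BuLi, THF, −78 °C; (+)-Ipc2BOMe, −78 °C; BF3·OEt2; 2, −78 °C; then NaOH, H2O2, 0 °C → rt
Reagents that add atoms: none
Why: Asymmetric alkoxyallylboration with a diisopinocampheylborane: kinetic deprotonation of 1 and boron transfer give the (Z)-γ-alkoxyallylborane 3, whose closed chair-like transition state with 2 turns the Z geometry into the syn 3,4-relationship while the isopinocampheyl groups select the aldehyde face, so both stereocentres should be set as 3S,4S.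

Step 2
Reactants: 4 (3S,4S)-3-(methoxymethoxy)-5-methylhexa-1,5-dien-4-ol
Product: 5 (3S,4S)-3-(methoxymethoxy)-5-methylhex-5-ene-1,4-diol
Conditions: disiamylborane [bis(3-methylbutan-2-yl)borane, from BH3·THF and 2-methylbut-2-ene, 2.5 equiv], THF, −10 → 0 °C; then NaOH, H2O2, 0 °C → rt
Reagents that add atoms: hydrogen peroxide, OO
Why: Hydroboration–oxidation: the hindered dialkylborane should react at the monosubstituted vinyl group well before the 1,1-disubstituted, α-branched isopropenyl group and place boron on the terminal carbon, so oxidation gives the primary alcohol without touching the stereocentres.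

Step 3
Reactants: 5 (3S,4S)-3-(methoxymethoxy)-5-methylhex-5-ene-1,4-diol
Product: 6 (4S,5S)-4-(methoxymethoxy)-5-(prop-1-en-2-yl)oxolan-2-one
Conditions: 2,2,6,6-tetramethylpiperidin-1-oxyl (TEMPO, 0.1 equiv), PhI(OAc)2 (2.5 equiv), CH2Cl2, rt
Reagents that add atoms: none
Why: Oxoammonium-mediated oxidative lactonisation: the primary alcohol is oxidised selectively, the aldehyde is trapped by the C4 hydroxyl as a lactol and oxidised on to the γ-lactone, in which the syn diol relationship appears as the cis 4,5-substitution.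

Step 4
Reactants: 6 (4S,5S)-4-(methoxymethoxy)-5-(prop-1-en-2-yl)oxolan-2-one
Product: 7 (4S,5S)-4-hydroxy-5-(prop-1-en-2-yl)oxolan-2-one
Conditions: HCl (0.5 M in MeOH), rt → 40 °C
Reagents that add atoms: none
Why: Acid-catalysed acetal exchange passes the methoxymethyl group to methanol; a γ-lactone that opens re-closes on concentration, and no stereocentre takes part.

Step 5
Reactants: 7 (4S,5S)-4-hydroxy-5-(prop-1-en-2-yl)oxolan-2-one
Product: 8 (4S,5S)-4-[(tert-butyldimethylsilyl)oxy]-5-(prop-1-en-2-yl)oxolan-2-one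
Conditions: t-BuMe2SiCl, imidazole, DMF, 0 °C → rt
Reagents that add atoms: tert-butyldimethylsilyl chloride, CC(C)(C)[Si](C)(C)Cl
Why: Standard silylation of a secondary alcohol installs an ether that tolerates enolates, hydroxide and the cycloaddition and is a poor leaving group at the later allylic C3 position.

Step 6
Reactants: 8 (4S,5S)-4-[(tert-butyldimethylsilyl)oxy]-5-(prop-1-en-2-yl)oxolan-2-one; 9 methyl acetate
Product: 11 methyl 2-[(4S,5S)-4-[(tert-butyldimethylsilyl)oxy]-2-hydroxy-5-(prop-1-en-2-yl)oxolan-2-yl]acetate, via lithium enolate 10 (not isolated)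
Conditions: 9 (2.4 equiv), LiN(iPr)2 (2.3 equiv), THF, −78 °C; then 8, −78 °C; AcOH quench at −78 °C
Reagents that add atoms: none
Why: Crossed Claisen-type addition of ester enolate 10 to the lactone carbonyl gives, after cold protonation, the hemiketal with C4 and C5 untouched; low temperature and the cold quench should suppress lactone enolisation and silyl migration.

Step 7
Reactants: 11 methyl 2-[(4S,5S)-4-[(tert-butyldimethylsilyl)oxy]-2-hydroxy-5-(prop-1-en-2-yl)oxolan-2-yl]acetate
Product: 12 methyl (2E)-2-[(4S,5S)-4-[(tert-butyldimethylsilyl)oxy]-5-(prop-1-en-2-yl)oxolan-2-ylidene]acetate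
Conditions: (1S)-(+)-camphor-10-sulfonic acid (5 mol %), 4 Å molecular sieves, CH2Cl2, 0 °C → rt
Reagents that add atoms: none
Why: Acid-catalysed cyclodehydration of the hemiketal through its oxocarbenium ion should give the conjugated exocyclic enol ether (a vinylogous carbonate), the favoured alkene isomer; mild acid and short contact are chosen to avoid ionising the C4 silyloxy group.

Step 8
Reactants: 12 methyl (2E)-2-[(4S,5S)-4-[(tert-butyldimethylsilyl)oxy]-5-(prop-1-en-2-yl)oxolan-2-ylidene]acetate
Product: 13 (2E)-2-[(4S,5S)-4-[(tert-butyldimethylsilyl)oxy]-5-(prop-1-en-2-yl)oxolan-2-ylidene]acetic acid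
Conditions: LiOH·H2O (5 equiv), THF/MeOH/H2O, 40 °C; then 1 M HCl to pH 4–5, 0 °C
Reagents that add atoms: lithium hydroxide, [Li+].[OH-]
Why: Saponification of the methyl ester; silyl ether and enol ether are stable to hydroxide, and only brief cold acidification is needed to free the β-alkoxyacrylic acid.

Step 9
Reactants: 13 (2E)-2-[(4S,5S)-4-[(tert-butyldimethylsilyl)oxy]-5-(prop-1-en-2-yl)oxolan-2-ylidene]acetic acid
Product: 15 (2S,3S)-5-[2,2-bis(trimethylsilyloxy)ethenyl]-3-[(tert-butyldimethylsilyl)oxy]-2-(prop-1-en-2-yl)-2,3-dihydrofuran, via trimethylsilyl ester 14 (not isolated)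
Conditions: LiN(iPr)2 (1.05 equiv), THF, −78 °C, then Me3SiCl (1.1 equiv), → 0 °C; recool to −78 °C, Me3SiCl (1.5 equiv), then LiN(iPr)2 (1.2 equiv) dropwise; → rt, pentane, filtration under Ar; used crude
Reagents that add atoms: chlorotrimethylsilane, C[Si](C)(C)Cl
Why: O-silylation of the carboxylate gives silyl ester 14, whose γ-deprotonation at the ring CH2 (vinylogous enolisation) with in situ O-silylation gives the bis(silyl) vinylketene acetal with the double bond moved into the ring; the internal quench keeps the dienolate short-lived so that the β-silyloxy group is not expelled, and the two stereocentres are not involved.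

Step 10
Reactants: 15 (2S,3S)-5-[2,2-bis(trimethylsilyloxy)ethenyl]-3-[(tert-butyldimethylsilyl)oxy]-2-(prop-1-en-2-yl)-2,3-dihydrofuran; 16 but-3-yn-2-one
Product: 19 1-[(2S,3S)-3-[(tert-butyldimethylsilyl)oxy]-6-hydroxy-2-(prop-1-en-2-yl)-2,3-dihydro-1-benzofuran-5-yl]ethan-1-one, via cycloadduct 17 (not isolated), via aryl trimethylsilyl ether 18 (not isolated)
Conditions: 16 (1.5 equiv), toluene (acid-free, base-washed glassware), 0 → 40 °C; then 0.5 M aq. citric acid/THF, 0 °C
Reagents that add atoms: none
Why: The electron-rich diene C3a=C7a–C7=C6 of 15 attacks the terminal (β) carbon of the ynone through C3a and closes from C6 onto the acyl-bearing carbon in a concerted but strongly asynchronous [4+2] cycloaddition, giving cyclohexa-1,4-diene 17 with a C6 bis(silyl) ketal and a doubly allylic C3a–H. Ionisation of one C6–OSiMe3 bond, assisted by the remaining silyloxy group and by O1 through C7=C7a, and loss of the C3a proton (1,4-elimination of trimethylsilanol) aromatise the ring to 18, whose aryl silyl ether is hydrolysed to the phenol in the mildly acidic work-up. The closest known reaction type is the Diels–Alder benzannulation of 1,1,3-trioxygenated butadienes (vinylketene acetals) with acetylenic ketones and esters to give resorcinol derivatives. The benzene ring is closed intermolecularly in the [4+2] mode, both new σ-bonds (C3a–C4 and C5–C6) forming across the diene termini. No lasting stereocentre is made: C3a is sp3 only in 17 and is flattened on aromatisation, while C2 and C3 are spectators. The step needs the acetyl at C5, which the polarisation of the partners secures (the C3a terminus, remote from the ketene acetal, pairs with the electrophilic β-carbon of the ynone), and it needs cycloaddition to outrun loss of the allylic C3 silyloxy group, which the acid-free medium and the poor leaving ability of that group should secure.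

Step 11
Reactants: 19 1-[(2S,3S)-3-[(tert-butyldimethylsilyl)oxy]-6-hydroxy-2-(prop-1-en-2-yl)-2,3-dihydro-1-benzofuran-5-yl]ethan-1-one
Product: 20 1-[(2S,3S)-3,6-dihydroxy-2-(prop-1-en-2-yl)-2,3-dihydro-1-benzofuran-5-yl]ethan-1-one
Conditions: Bu4NF, AcOH (1:1), THF, 0 °C → rt
Reagents that add atoms: none
Why: Fluoride-mediated desilylation; buffering with acetic acid avoids a free phenoxide and strongly basic conditions, and the stereocentres are not involved.

Step 12
Reactants: 21 (E)-but-2-enal (crotonaldehyde)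
Product: 22 (Z)-2-iodobut-2-enal
Conditions: I2, K2CO3, 4-(dimethylamino)pyridine (0.2 equiv), THF/H2O (1:1), rt
Reagents that add atoms: iodine, II
Why: α-Iodination of the enal by a Baylis–Hillman-type addition–elimination (amine conjugate addition, iodination of the enolate, elimination); the formyl group stays trans to the methyl group, so iodine should end up cis to methyl (Z).

Step 13
Reactants: 22 (Z)-2-iodobut-2-enal
Product: 23 (Z)-2-iodobut-2-en-1-ol
Conditions: NaBH4, MeOH, 0 °C
Reagents that add atoms: none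
Why: 1,2-Reduction of the aldehyde by borohydride leaves the vinyl iodide and its geometry untouched.

Step 14
Reactants: 23 (Z)-2-iodobut-2-en-1-ol
Product: 25 (Z)-2-(hydroxymethyl)but-2-enoic acid, via dilithio alkoxide 24 (not isolated)
Conditions: t-BuLi (3.1 equiv), Et2O, −78 °C; then excess CO2, −78 °C → rt; 1 M HCl
Reagents that add atoms: carbon dioxide, O=C=O
Why: Deprotonation and iodine–lithium exchange proceed with retention of alkene geometry at −78 °C, and carboxylation of vinyllithium 24 places the carboxyl group cis to the methyl group, giving the Z (angelate-type) acid.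

Step 15
Reactants: 25 (Z)-2-(hydroxymethyl)but-2-enoic acid
Product: 26 (Z)-2-(acetoxymethyl)but-2-enoic acid
Conditions: AcCl (2 equiv), CH2Cl2, 0 °C → rt; then H2O/THF
Reagents that add atoms: acetyl chloride, CC(=O)Cl
Why: O-Acetylation of the primary allylic alcohol without base; any mixed anhydride at the carboxyl group is hydrolysed in the aqueous work-up, and the Z alkene never meets a nucleophilic amine.

Step 16
Reactants: 20 1-[(2S,3S)-3,6-dihydroxy-2-(prop-1-en-2-yl)-2,3-dihydro-1-benzofuran-5-yl]ethan-1-one; 26 (Z)-2-(acetoxymethyl)but-2-enoic acid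
Product: 28 (2S,3S)-5-acetyl-6-hydroxy-2-(prop-1-en-2-yl)-2,3-dihydro-1-benzofuran-3-yl (2Z)-2-(acetoxymethyl)but-2-enoate, via acid chloride 27 (not isolated)
Conditions: 26 (1.4 equiv), 1-chloro-N,N,2-trimethylprop-1-en-1-amine (1.3 equiv), CH2Cl2, 0 °C → rt; then 20, 2,6-lutidine (2 equiv), CH2Cl2, −20 °C → rt
Reagents that add atoms: none
Why: Esterification through acid chloride 27, made under neutral conditions with an α-chloroenamine kept in deficit to 26, and a hindered non-nucleophilic base: the aliphatic C3 hydroxyl should react while the C6 phenol, held in a six-membered hydrogen bond to the C5 acetyl and not deprotonated by lutidine, stays free, and the absence of a nucleophilic catalyst protects the Z alkene and the allylic acetate; acylation on oxygen leaves C2 and C3 unchanged.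

Compound list
1 | allyl methoxymethyl ether [3-(methoxymethoxy)prop-1-ene] | C=CCOCOC | starting material
2 | methacrolein (2-methylprop-2-enal) | C=C(C)C=O | starting material
3 | [(Z)-3-(methoxymethoxy)prop-2-en-1-yl]bis[(1S,2R,3S,5S)-isopinocampheyl]borane | COCO/C=C\CB([C@H]1C[C@H]2C[C@H](C2(C)C)[C@@H]1C)[C@H]1C[C@H]2C[C@H](C2(C)C)[C@@H]1C | intermediate
4 | (3S,4S)-3-(methoxymethoxy)-5-methylhexa-1,5-dien-4-ol | C=C(C)[C@@H]([C@@H](OCOC)C=C)O | intermediate
5 | (3S,4S)-3-(methoxymethoxy)-5-methylhex-5-ene-1,4-diol | C=C(C)[C@@H]([C@@H](OCOC)CCO)O | intermediate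
6 | (4S,5S)-4-(methoxymethoxy)-5-(prop-1-en-2-yl)oxolan-2-one (cis lactone) | C=C(C)[C@@H]1OC(=O)C[C@@H]1OCOC | intermediate
7 | (4S,5S)-4-hydroxy-5-(prop-1-en-2-yl)oxolan-2-one | C=C(C)[C@@H]1OC(=O)C[C@@H]1O | intermediate
8 | (4S,5S)-4-[(tert-butyldimethylsilyl)oxy]-5-(prop-1-en-2-yl)oxolan-2-one | C=C(C)[C@@H]1OC(=O)C[C@@H]1O[Si](C)(C)C(C)(C)C | intermediate
9 | methyl acetate | COC(C)=O | starting material
10 | lithium 1-methoxyethen-1-olate (lithium enolate of methyl acetate) | [Li]OC(=C)OC | intermediate
11 | methyl 2-[(4S,5S)-4-[(tert-butyldimethylsilyl)oxy]-2-hydroxy-5-(prop-1-en-2-yl)oxolan-2-yl]acetate (hemiketal, C2 epimers) | C=C(C)[C@@H]1OC(O)(CC(=O)OC)C[C@@H]1O[Si](C)(C)C(C)(C)C | intermediate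
12 | methyl (2E)-2-[(4S,5S)-4-[(tert-butyldimethylsilyl)oxy]-5-(prop-1-en-2-yl)oxolan-2-ylidene]acetate | C=C(C)[C@@H]1O/C(=C/C(=O)OC)C[C@@H]1O[Si](C)(C)C(C)(C)C | intermediate
13 | (2E)-2-[(4S,5S)-4-[(tert-butyldimethylsilyl)oxy]-5-(prop-1-en-2-yl)oxolan-2-ylidene]acetic acid | C=C(C)[C@@H]1O/C(=C/C(=O)O)C[C@@H]1O[Si](C)(C)C(C)(C)C | intermediate
14 | trimethylsilyl (2E)-2-[(4S,5S)-4-[(tert-butyldimethylsilyl)oxy]-5-(prop-1-en-2-yl)oxolan-2-ylidene]acetate | C=C(C)[C@@H]1O/C(=C/C(=O)O[Si](C)(C)C)C[C@@H]1O[Si](C)(C)C(C)(C)C | intermediate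
15 | (2S,3S)-5-[2,2-bis(trimethylsilyloxy)ethenyl]-3-[(tert-butyldimethylsilyl)oxy]-2-(prop-1-en-2-yl)-2,3-dihydrofuran (cis) | C=C(C)[C@@H]1OC(C=C(O[Si](C)(C)C)O[Si](C)(C)C)=C[C@@H]1O[Si](C)(C)C(C)(C)C | intermediate
16 | but-3-yn-2-one | CC(=O)C#C | starting material
17 | 1-[(2S,3S)-3-[(tert-butyldimethylsilyl)oxy]-2-(prop-1-en-2-yl)-6,6-bis(trimethylsilyloxy)-2,3,3a,6-tetrahydro-1-benzofuran-5-yl]ethan-1-one (C3a epimers) | C=C(C)[C@@H]1OC2=CC(O[Si](C)(C)C)(O[Si](C)(C)C)C(C(C)=O)=CC2[C@@H]1O[Si](C)(C)C(C)(C)C | intermediate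
18 | 1-[(2S,3S)-3-[(tert-butyldimethylsilyl)oxy]-2-(prop-1-en-2-yl)-6-(trimethylsilyloxy)-2,3-dihydro-1-benzofuran-5-yl]ethan-1-one | C=C(C)[C@@H]1Oc2cc(O[Si](C)(C)C)c(C(C)=O)cc2[C@@H]1O[Si](C)(C)C(C)(C)C | intermediate
19 | 1-[(2S,3S)-3-[(tert-butyldimethylsilyl)oxy]-6-hydroxy-2-(prop-1-en-2-yl)-2,3-dihydro-1-benzofuran-5-yl]ethan-1-one (cis) | C=C(C)[C@@H]1Oc2cc(O)c(C(C)=O)cc2[C@@H]1O[Si](C)(C)C(C)(C)C | intermediate
20 | 1-[(2S,3S)-3,6-dihydroxy-2-(prop-1-en-2-yl)-2,3-dihydro-1-benzofuran-5-yl]ethan-1-one | C=C(C)[C@@H]1Oc2cc(O)c(C(C)=O)cc2[C@@H]1O | intermediate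
21 | (E)-but-2-enal (crotonaldehyde) | C/C=C/C=O | starting material
22 | (Z)-2-iodobut-2-enal | C/C=C(\I)C=O | intermediate
23 | (Z)-2-iodobut-2-en-1-ol | C/C=C(\I)CO | intermediate
24 | lithium (2E)-2-lithiobut-2-en-1-olate (lithium cis to methyl) | C/C=C(\[Li])CO[Li] | intermediate
25 | (Z)-2-(hydroxymethyl)but-2-enoic acid | C/C=C(\C(=O)O)CO | intermediate
26 | (Z)-2-(acetoxymethyl)but-2-enoic acid | C/C=C(\C(=O)O)COC(C)=O | intermediate
27 | (Z)-2-(acetoxymethyl)but-2-enoyl chloride | C/C=C(\C(=O)Cl)COC(C)=O | intermediate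
28 | (2S,3S)-5-acetyl-6-hydroxy-2-(prop-1-en-2-yl)-2,3-dihydro-1-benzofuran-3-yl (2Z)-2-(acetoxymethyl)but-2-enoate (CNP0193314.1) | C=C(C)[C@@H]1Oc2cc(O)c(C(C)=O)cc2[C@@H]1OC(=O)/C(=C\C)COC(C)=O | target

Total step count: 16. Longest linear sequence: 12 steps (steps 1–11 and 16); the side-chain acid takes steps 12–15.

Steps most likely to fail

Step 10. A slow cycloaddition would leave room for ionisation of the allylic C3–O bond of the diene with aromatisation to a furan, for hydrolysis of the bis(silyl) acetal, or for Michael-type attack through C7 without ring closure. The fallback leaves the route at ester 12 and changes the diene class to an alkyl silyl vinylketene acetal. γ-Deprotonation of 12 with LiN(iPr)2 in the presence of Me3SiCl at −78 °C should give (2S,3S)-3-[(tert-butyldimethylsilyl)oxy]-5-[2-methoxy-2-(trimethylsilyloxy)ethenyl]-2-(prop-1-en-2-yl)-2,3-dihydrofuran F1, a type of diene made directly from 3-alkoxy-2-enoate esters and established in cycloadditions with acetylenic carbonyl compounds. Reaction with 16 in toluene should give the mixed-ketal cycloadduct F2. Aqueous acid then removes the silyl group and expels methanol from C6, and the resulting dienone tautomerises to phenol 19, where the route is rejoined; step 8 is then not needed.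

Step 9. The lithium dienolate may expel the C3 silanolate (vinylogous β-elimination), which ends in a furan-2-ylacetic acid derivative, or the amide base may attack silicon of the silyl ester instead of removing the γ-proton. The fallback sets out from acid 13 and replaces the silyl ether by an oxido group during the deprotonation. Bu4NF/AcOH should give (2E)-2-[(4S,5S)-4-hydroxy-5-(prop-1-en-2-yl)oxolan-2-ylidene]acetic acid F3. With LiN(iPr)2 (3.3 equiv, −78 → −20 °C) the C3 oxygen is a lithium alkoxide, which cannot leave (the principle behind alkylations of β-hydroxy ester dianions). Me3SiCl then silylates all three oxygens to (2S,3S)-5-[2,2-bis(trimethylsilyloxy)ethenyl]-2-(prop-1-en-2-yl)-3-(trimethylsilyloxy)-2,3-dihydrofuran F4. Cycloaddition with 16 as in step 10 gives the tris(trimethylsilyl) cycloadduct F5, and the acidic work-up cleaves every trimethylsilyl group, so diol 20 is reached directly and step 11 is not needed.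

Step 16. Chloride or base may add to C3 of the activated 2-(acetoxymethyl)enoyl donor and eliminate again, which would erode the Z geometry or transpose the allylic acetate; some acylation of the phenol may also compete. The fallback sets out from iodo alcohol 23 and carries the side chain without an allylic leaving group. Silylation (t-BuMe2SiCl, imidazole) should give tert-butyl{[(Z)-2-iodobut-2-en-1-yl]oxy}dimethylsilane F6, and t-BuLi then CO2 should give (Z)-2-{[(tert-butyldimethylsilyl)oxy]methyl}but-2-enoic acid F7. Its acid chloride, made and used as in step 16, should esterify 20 to (2S,3S)-5-acetyl-6-hydroxy-2-(prop-1-en-2-yl)-2,3-dihydro-1-benzofuran-3-yl (2Z)-2-{[(tert-butyldimethylsilyl)oxy]methyl}but-2-enoate F8. HF·pyridine buffered with pyridine removes the primary silyl ether to give (2S,3S)-5-acetyl-6-hydroxy-2-(prop-1-en-2-yl)-2,3-dihydro-1-benzofuran-3-yl (2Z)-2-(hydroxymethyl)but-2-enoate F9. Ac2O/pyridine at 0 °C should then acetylate the primary allylic alcohol faster than the hydrogen-bonded phenol and give target 28.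

Further compounds
F1 | step 10 | (2S,3S)-3-[(tert-butyldimethylsilyl)oxy]-5-[2-methoxy-2-(trimethylsilyloxy)ethenyl]-2-(prop-1-en-2-yl)-2,3-dihydrofuran (ketene acetal geometry not defined) | C=C(C)[C@@H]1OC(C=C(OC)O[Si](C)(C)C)=C[C@@H]1O[Si](C)(C)C(C)(C)C
F2 | step 10 | 1-[(2S,3S)-3-[(tert-butyldimethylsilyl)oxy]-6-methoxy-2-(prop-1-en-2-yl)-6-(trimethylsilyloxy)-2,3,3a,6-tetrahydro-1-benzofuran-5-yl]ethan-1-one (C3a and C6 epimers) | C=C(C)[C@@H]1OC2=CC(OC)(O[Si](C)(C)C)C(C(C)=O)=CC2[C@@H]1O[Si](C)(C)C(C)(C)C
F3 | step 9 | (2E)-2-[(4S,5S)-4-hydroxy-5-(prop-1-en-2-yl)oxolan-2-ylidene]acetic acid | C=C(C)[C@@H]1O/C(=C/C(=O)O)C[C@@H]1O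
F4 | step 9 | (2S,3S)-5-[2,2-bis(trimethylsilyloxy)ethenyl]-2-(prop-1-en-2-yl)-3-(trimethylsilyloxy)-2,3-dihydrofuran | C=C(C)[C@@H]1OC(C=C(O[Si](C)(C)C)O[Si](C)(C)C)=C[C@@H]1O[Si](C)(C)C
F5 | step 9 | 1-[(2S,3S)-2-(prop-1-en-2-yl)-3,6,6-tris(trimethylsilyloxy)-2,3,3a,6-tetrahydro-1-benzofuran-5-yl]ethan-1-one (C3a epimers) | C=C(C)[C@@H]1OC2=CC(O[Si](C)(C)C)(O[Si](C)(C)C)C(C(C)=O)=CC2[C@@H]1O[Si](C)(C)C
F6 | step 16 | tert-butyl{[(Z)-2-iodobut-2-en-1-yl]oxy}dimethylsilane | C/C=C(\I)CO[Si](C)(C)C(C)(C)C
F7 | step 16 | (Z)-2-{[(tert-butyldimethylsilyl)oxy]methyl}but-2-enoic acid | C/C=C(\C(=O)O)CO[Si](C)(C)C(C)(C)C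
F8 | step 16 | (2S,3S)-5-acetyl-6-hydroxy-2-(prop-1-en-2-yl)-2,3-dihydro-1-benzofuran-3-yl (2Z)-2-{[(tert-butyldimethylsilyl)oxy]methyl}but-2-enoate | C=C(C)[C@@H]1Oc2cc(O)c(C(C)=O)cc2[C@@H]1OC(=O)/C(=C\C)CO[Si](C)(C)C(C)(C)C
F9 | step 16 | (2S,3S)-5-acetyl-6-hydroxy-2-(prop-1-en-2-yl)-2,3-dihydro-1-benzofuran-3-yl (2Z)-2-(hydroxymethyl)but-2-enoate | C=C(C)[C@@H]1Oc2cc(O)c(C(C)=O)cc2[C@@H]1OC(=O)/C(=C\C)CO
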